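**Plan**

1. Ring numbering: O1, C2 (3,4-dimethoxyphenyl), C3 (CH2OH), C4 (aroyl), C5 (CH2). The enabling feature is the ether triad C2–O1–C5, benzylic at C2 and unsubstituted at C5, with each carbon bonded to one carbon of the vicinal pair C3–C4 that carries two one-carbon oxygenated branches. This is a carbonyl ylide (veratraldehyde oxygen plus CH2) laid across a but-2-ene-1,4-dioxygenated dipolarophile.
2. Retrosynthesis: invert C4 (alpha to the ketone); cut the aryl–C(=O) bond to an aryllithium and a cis-fused lactone; take the lactone back to an all-cis diol; cut C2–C3 and C4–C5 together by a (3+2) cycloaddition to a nonstabilised carbonyl ylide and (5R)-5-(l-menthyloxy)furan-2(5H)-one.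
3. Forward: the oxolane ring is built in one operation onto the butenolide, which serves as a temporary lactone ring. LiAlH4 opens it and removes the menthyloxy helper; the lactone is re-formed with its carbonyl on the C4 branch; the aryllithium opens it to the ketol; base sets C4.
4. The ylide is polarised (nucleophilic CH2, cationic benzylic carbon), so the activating carbonyl must sit on the C3 branch during the cycloaddition. That is why the carbonyl is transposed afterwards instead of using the aroyl enone directly.
5. Stereochemistry: the acetal centre of the butenolide fixes the face (C3, C4, absolute); the endo transition state puts the aryl group cis to the C3 branch (C2); the Z-alkene gives 3,4-cis, corrected at the end by thermodynamic epimerisation to 3,4-trans.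

Key step: step 2

Remark: compounds 1, 2, 4 and 10 are taken as commercially available; the target is made with the configuration drawn (aryl and CH2OH cis, CH2OH and aroyl trans).

**Step 1**
Reactants: 1 3,4-dimethoxybenzaldehyde; 2 (trimethylsilyl)methanol
Product: 3 4-{bis[(trimethylsilyl)methoxy]methyl}-1,2-dimethoxybenzene
Conditions: 2 (2.3 equiv), p-TsOH·H2O (2 mol%), cyclohexane, reflux with a water separator; Et3N before work-up
Reagents that add atoms: none
Why: Acid-catalysed acetalisation driven by azeotropic removal of water should give the bis(silylmethyl) acetal; the Si–C bond tolerates catalytic acid and no stereocentre is formed.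

**Step 2**
Reactants: 3 4-{bis[(trimethylsilyl)methoxy]methyl}-1,2-dimethoxybenzene; 4 (5R)-5-[(1R,2S,5R)-menthyloxy]furan-2(5H)-one (menthyl = 5-methyl-2-(propan-2-yl)cyclohexyl)
Product: 7 (3R,3aS,6S,6aR)-6-(3,4-dimethoxyphenyl)-3-[(1R,2S,5R)-menthyloxy]tetrahydro-1H,3H-furo[3,4-c]furan-1-one, via alpha-chloro ether 5 (not isolated), via carbonyl ylide 6 (not isolated)
Conditions: 3 (1.5 equiv), AcCl (1.05 equiv per 3), CH2Cl2, 0 °C, volatiles removed cold; then 4 (1 equiv), CsF (3 equiv), MeCN, 0 °C to rt
Reagents that add atoms: none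
Why: Fluoride removes the silyl group of the alpha-chloro ether 5 as Me3SiF while chloride leaves from the benzylic carbon (1,3-elimination), giving the nonstabilised carbonyl ylide 6, a C–O–C dipole that adds across the C3=C4 bond of butenolide 4 in a concerted, asynchronous (3+2) cycloaddition. The closest known reaction type is the fluoride-induced generation of nonstabilised carbonyl ylides from alpha-chloroalkyl silylmethyl ethers and their cycloaddition to alpha,beta-unsaturated esters and lactones. The oxolane ring closes in an intermolecular (3+2) mode, suprafacial on both partners, so both new C–C bonds (C2–C3 and C4–C5) lie on one face of the lactone and the ring fusion is necessarily cis. Regiochemistry should follow the polarity of the dipole: the CH2 terminus that lost silicon is the nucleophilic end and bonds to the beta-carbon of the enoate, while the benzylic terminus, an oxocarbenium carbon stabilised by the dimethoxyphenyl ring, is closed by the alpha-carbon. C3 and C4 are controlled by the acetal stereocentre of 4 (addition anti to the menthyloxy group), and C2 by the endo transition state of the ylide with its aryl group in the outer (E) position, where the ylide oxygen and the electron-rich aryl ring lie over the lactone carbonyl, so the aryl group ends up cis to the lactone ring. The step therefore needs regio-, facial and endo selectivity; the first two are secured by the single acceptor group and the rigid chiral acetal of 4, while the third rests only on secondary interactions and is the weakest point.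

**Step 3**
Reactants: 7 (3R,3aS,6S,6aR)-6-(3,4-dimethoxyphenyl)-3-[(1R,2S,5R)-menthyloxy]tetrahydro-1H,3H-furo[3,4-c]furan-1-one
Product: 8 [(2S,3S,4R)-2-(3,4-dimethoxyphenyl)oxolane-3,4-diyl]dimethanol (all-cis)
Conditions: LiAlH4 (2 equiv), THF, 0 °C to rt; H2O quench, filtration
Reagents that add atoms: none
Why: Hydride reduction of the lactone and of the acyloxy acetal (which opens to an aldehyde and releases menthol) should give the 1,4-diol; the ring stereocentres should survive because the transient aldehydes are reduced faster than they enolise.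

**Step 4**
Reactants: 8 [(2S,3S,4R)-2-(3,4-dimethoxyphenyl)oxolane-3,4-diyl]dimethanol
Product: 9 (3aS,4S,6aS)-4-(3,4-dimethoxyphenyl)tetrahydro-1H,3H-furo[3,4-c]furan-1-one
Conditions: TEMPO (10 mol%), PhI(OAc)2 (2.5 equiv), CH2Cl2, rt
Reagents that add atoms: none
Why: In this oxoammonium-mediated oxidative lactonisation of a 1,4-diol, the less hindered hydroxymethyl group on C4 (not flanked by the cis aryl group) should be oxidised first, the aldehyde trapped as the lactol by the cis hydroxymethyl group on C3 and oxidised on to the lactone.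

**Step 5**
Reactants: 9 (3aS,4S,6aS)-4-(3,4-dimethoxyphenyl)tetrahydro-1H,3H-furo[3,4-c]furan-1-one; 10 5-bromo-1,2,3-trimethoxybenzene
Product: 12 (3,4,5-trimethoxyphenyl)[(3S,4S,5S)-5-(3,4-dimethoxyphenyl)-4-(hydroxymethyl)oxolan-3-yl]methanone (cis ketol), via aryllithium 11 (not isolated)
Conditions: 10 (1.15 equiv), n-BuLi (1.1 equiv), THF, −78 °C; then 9 in THF, −78 °C; aq. NH4Cl at −78 °C
Reagents that add atoms: none
Why: Bromine–lithium exchange followed by addition of the aryllithium to the gamma-lactone at low temperature should stop at the lithium hemiketalate, which on protonation gives the gamma-hydroxy aryl ketone (in ring–chain equilibrium with its bicyclic hemiketal) with the cis arrangement retained.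

**Step 6**
Reactants: 12 (3,4,5-trimethoxyphenyl)[(3S,4S,5S)-5-(3,4-dimethoxyphenyl)-4-(hydroxymethyl)oxolan-3-yl]methanone
Product: 13 (3,4,5-trimethoxyphenyl)[(3R,4S,5S)-5-(3,4-dimethoxyphenyl)-4-(hydroxymethyl)oxolan-3-yl]methanone (target)
Conditions: DBU (0.2 equiv), CH2Cl2, rt
Reagents that add atoms: none
Why: Base-catalysed epimerisation (enolisation and reprotonation) at C4, the only CH alpha to the ketone, should equilibrate to the 3,4-trans isomer, which relieves the all-cis arrangement on the oxolane ring; C2 and C3 carry no acidic hydrogen and stay as set.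

**Compound list**

1 | 3,4-dimethoxybenzaldehyde | COc1ccc(C=O)cc1OC | starting material
2 | (trimethylsilyl)methanol | C[Si](C)(C)CO | starting material
3 | 4-{bis[(trimethylsilyl)methoxy]methyl}-1,2-dimethoxybenzene | COc1ccc(C(OC[Si](C)(C)C)OC[Si](C)(C)C)cc1OC | intermediate
4 | (5R)-5-[(1R,2S,5R)-menthyloxy]furan-2(5H)-one | O=C1C=C[C@H](O[C@@H]2C[C@H](C)CC[C@H]2C(C)C)O1 | starting material
5 | 4-{chloro[(trimethylsilyl)methoxy]methyl}-1,2-dimethoxybenzene (racemic alpha-chloro ether) | COc1ccc(C(Cl)OC[Si](C)(C)C)cc1OC | intermediate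
6 | carbonyl ylide from 3,4-dimethoxybenzaldehyde and CH2 | COc1ccc(C=[O+][CH2-])cc1OC | intermediate
7 | (3R,3aS,6S,6aR)-6-(3,4-dimethoxyphenyl)-3-[(1R,2S,5R)-menthyloxy]tetrahydro-1H,3H-furo[3,4-c]furan-1-one | O=C1O[C@@H](O[C@@H]3C[C@H](C)CC[C@H]3C(C)C)[C@@H]2CO[C@H](c4ccc(OC)c(OC)c4)[C@H]12 | intermediate
8 | [(2S,3S,4R)-2-(3,4-dimethoxyphenyl)oxolane-3,4-diyl]dimethanol | OC[C@@H]1CO[C@H](c2ccc(OC)c(OC)c2)[C@@H]1CO | intermediate
9 | (3aS,4S,6aS)-4-(3,4-dimethoxyphenyl)tetrahydro-1H,3H-furo[3,4-c]furan-1-one | O=C1OC[C@H]2[C@@H](c3ccc(OC)c(OC)c3)OC[C@@H]12 | intermediate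
10 | 5-bromo-1,2,3-trimethoxybenzene | COc1cc(Br)cc(OC)c1OC | starting material
11 | (3,4,5-trimethoxyphenyl)lithium | [Li]c1cc(OC)c(OC)c(OC)c1 | intermediate
12 | (3,4,5-trimethoxyphenyl)[(3S,4S,5S)-5-(3,4-dimethoxyphenyl)-4-(hydroxymethyl)oxolan-3-yl]methanone (cis ketol, open form drawn) | COc1ccc([C@H]2OC[C@@H](C(=O)c3cc(OC)c(OC)c(OC)c3)[C@H]2CO)cc1OC | intermediate
13 | (3,4,5-trimethoxyphenyl)[(3R,4S,5S)-5-(3,4-dimethoxyphenyl)-4-(hydroxymethyl)oxolan-3-yl]methanone | COc1ccc([C@H]2OC[C@H](C(=O)c3cc(OC)c(OC)c(OC)c3)[C@H]2CO)cc1OC | target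

**Step count and risks**

Total step count: 6. Longest linear sequence: 6 steps (from 1).

Steps most likely to fail:

Step 2. The risk is poor endo/exo selectivity, which would place the aryl group trans to the lactone ring and lead to the C2-epimeric series. The fallback sets out from 3 and returns at 8, and removes the endo/exo question by using an alkyne. The ylide 6 is generated from 3 as before (AcCl, then CsF, MeCN) and trapped with di-l-menthyl but-2-ynedioate F1, itself made from acetylenedicarboxylic acid and l-menthol (p-TsOH, toluene, water removal). This should give the 2,5-dihydrofuran diester F2 together with its C2 epimer F3, which are separated by chromatography or crystallisation, the menthyl esters serving as a covalent resolving handle. cis-Hydrogenation of F2 (H2, 5% Rh on Al2O3, EtOAc) from the face opposite to the aryl group should give the all-cis diester F4, and LiAlH4 in THF reduces F4 to diol 8.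

Step 4. The risk is insufficient site selectivity between the two primary alcohols, with oxidation of the hindered hydroxymethyl group giving the regioisomeric lactone. The fallback sets out from 7 and returns at 12, and keeps the two branches differentiated by the oxidation levels delivered in the cycloaddition. Brief saponification of 7 (LiOH, THF–H2O, 0 °C, then citric acid) should give the hydroxy lactone F5, the ring tautomer of the aldehyde acid. 3,4,5-Trimethoxyphenylmagnesium bromide (3 equiv, THF, 0 °C, acidic work-up) adds to the aldehyde carbon and the product relactonises to the aryl lactone F6. LiAlH4 gives the diol F7, and MnO2 in CH2Cl2 oxidises only the benzylic alcohol to give 12.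

Step 6. The risk is incomplete epimerisation because the cis isomer is held as its bicyclic hemiketal; opening of the ring by beta-elimination of O1 could also compete. The fallback sets out from 12 and returns at 13, and blocks the hemiketal. Silylation (TBSCl, imidazole, DMF) gives the open cis ketone silyl ether F8, DBU in CH2Cl2 should then equilibrate it to the trans silyl ether F9, and HF·pyridine in THF removes the silyl group to give 13.

**Further compounds**

F1 | step 2 | bis[(1R,2S,5R)-menthyl] but-2-ynedioate | CC(C)[C@@H]1CC[C@@H](C)C[C@H]1OC(=O)C#CC(=O)O[C@@H]1C[C@H](C)CC[C@H]1C(C)C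
F2 | step 2 | bis[(1R,2S,5R)-menthyl] (2R)-2-(3,4-dimethoxyphenyl)-2,5-dihydrofuran-3,4-dicarboxylate | COc1ccc([C@H]2OCC(C(=O)O[C@@H]3C[C@H](C)CC[C@H]3C(C)C)=C2C(=O)O[C@@H]3C[C@H](C)CC[C@H]3C(C)C)cc1OC
F3 | step 2 | bis[(1R,2S,5R)-menthyl] (2S)-2-(3,4-dimethoxyphenyl)-2,5-dihydrofuran-3,4-dicarboxylate (unwanted C2 epimer) | COc1ccc([C@@H]2OCC(C(=O)O[C@@H]3C[C@H](C)CC[C@H]3C(C)C)=C2C(=O)O[C@@H]3C[C@H](C)CC[C@H]3C(C)C)cc1OC
F4 | step 2 | bis[(1R,2S,5R)-menthyl] (2S,3R,4S)-2-(3,4-dimethoxyphenyl)oxolane-3,4-dicarboxylate (all-cis) | CC(C)[C@@H]1CC[C@@H](C)C[C@H]1OC(=O)[C@@H]1CO[C@H](c2ccc(OC)c(OC)c2)[C@@H]1C(=O)O[C@@H]1C[C@H](C)CC[C@H]1C(C)C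
F5 | step 4 | (3aS,6S,6aR)-6-(3,4-dimethoxyphenyl)-3-hydroxytetrahydro-1H,3H-furo[3,4-c]furan-1-one (anomer mixture) | O=C1OC(O)[C@@H]2CO[C@H](c3ccc(OC)c(OC)c3)[C@H]12
F6 | step 4 | (3aS,6S,6aR)-6-(3,4-dimethoxyphenyl)-3-(3,4,5-trimethoxyphenyl)tetrahydro-1H,3H-furo[3,4-c]furan-1-one (epimers at C3) | O=C1OC(c3cc(OC)c(OC)c(OC)c3)[C@@H]2CO[C@H](c4ccc(OC)c(OC)c4)[C@H]12
F7 | step 4 | [(3S,4S,5S)-5-(3,4-dimethoxyphenyl)-4-(hydroxymethyl)oxolan-3-yl](3,4,5-trimethoxyphenyl)methanol (carbinol epimers) | OC(c3cc(OC)c(OC)c(OC)c3)[C@@H]1CO[C@H](c2ccc(OC)c(OC)c2)[C@@H]1CO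
F8 | step 6 | tert-butyldimethylsilyl ether of cis ketol 12 | COc1ccc([C@H]2OC[C@@H](C(=O)c3cc(OC)c(OC)c(OC)c3)[C@H]2CO[Si](C)(C)C(C)(C)C)cc1OC
F9 | step 6 | tert-butyldimethylsilyl ether of target 13 | COc1ccc([C@H]2OC[C@H](C(=O)c3cc(OC)c(OC)c(OC)c3)[C@H]2CO[Si](C)(C)C(C)(C)C)cc1OC
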